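## Compound numbering used throughout

1 2,4,6-trihydroxybenzaldehyde · 2 its 4-O-methyl ether · 3 mono-MOM ether of 2 · 4 Mannich base of 3 · 5 ammonium iodide (in situ) · 6 formyl ortho-quinone methide (in situ) · 7 formyl sulfone · 8 ring A sulfone with C8 dioxolane · 9 2-bromo-5-methoxyphenol · 10 MOM ether of 9 · 11 aryllithium (in situ) · 12 arylethanol · 13 prenyl bromide · 14 dilithiated alcohol (in situ) · 15 prenylated arylethanol · 16 arylacetaldehyde (in situ) · 17 ring B arylacetic acid · 18 mixed pivalic anhydride (in situ) · 19 dioxolane ortho-quinone methide (in situ) · 20 dihydrocoumarin · 21 phenol–alcohol · 22 protected isoflavan · 23 target.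

## Analysis of the target

The target is an isoflavan: a chroman (ring A fused to the oxygen heterocycle, ring C) that carries aryl ring B at C3. Ring A is pentasubstituted: O1 at C8a, a formyl group at C8, a free hydroxyl at C7 hydrogen-bonded to that formyl group, hydrogen at C6 and a methoxy group at C5. Ring B carries a free 2'-hydroxyl, a 3'-prenyl group and a 4'-methoxy group. C3 is the only stereocentre and is R (C2 > C1' > C4 > H); it is tertiary, benzylic and remote from any group that could direct its formation. The sensitive functions are the electron-rich salicylaldehyde unit, the two phenols and the trisubstituted prenyl alkene. The alkene rules out catalytic hydrogenation, electrophilic oxidants and strong protic acid next to the free 2'-phenol. The difficulty is twofold: an isolated stereocentre must be set absolutely, and two differently oxygenated arenes must be joined through a three-carbon bridge without regiochemical ambiguity at C8 or damage to the prenyl group. The strategy rests on C4: it is a benzylic methylene ortho to the phenolic oxygen O1 of ring A, so C4a–C4 together with C8a–O1 is a latent ortho-quinone methide, and C3–C2 is the α-carbon and carboxyl carbon of a ring B arylacetic acid at a higher oxidation level.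

## Retrosynthetic reasoning

**23 from 22.** The two free phenols and the aldehyde are masked as two MOM ethers and a dioxolane. All three are acetals, so one mild acid treatment releases 23 as the last step. No oxidation, reduction or base is then needed in the presence of the free salicylaldehyde and the ortho-prenylphenol.

**22 from 21, and 21 from 20.** The O1–C2 ether bond is cut to give phenol–alcohol 21, which recloses by intramolecular Mitsunobu etherification at a primary carbon; C3 is untouched. Compound 21 is the hydride reduction product of lactone 20. This detour through the lactone is what allows C2 to arrive as a carboxyl carbon, which is the handle for asymmetric enolate chemistry at C3.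

**20 from 8 and 17 (key disconnection).** C3–C4 and the O1–C2 acyl bond are cut together. Ring A then becomes ortho-quinone methide 19, released from sulfone 8, and ring B becomes acid 17, activated as mixed anhydride 18 and bound to a chiral isothiourea as an ammonium enolate. The cut is made here because it is the only place where the stereocentre, the last C–C bond and ring C arise in one catalytic step from two arenes of similar size. The methide carbon C4 is unsubstituted, so only the enolate face has to be controlled.

**8 from 7.** The C8 dioxolane is taken back to the formyl group of sulfone 7. An ortho-hydroxyaryl dioxolane on a trioxygenated ring is the most acid-labile group of the whole route, so it is put on in the last operation of the ring A branch and carried straight into the key step. The forward reaction must acetalise a chelated aldehyde with an acid too weak to touch the MOM ether, and it must avoid base altogether, because base would expel sulfinate from 7 or 8.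

**7 from 4 through 5 and 6.** The C4–S bond is formed by elimination–addition: Mannich base 4 is quaternised to 5, which loses its amine to give methide 6, and sulfinate adds. The sulfone is preferred to the ammonium salt as the stored precursor because sulfinate, unlike a liberated tertiary amine, cannot act as a competing achiral acyl-transfer catalyst in the key step.

**4 from 3.** The C4a–C4 bond comes from ortho-aminomethylation of phenol 3. Its only free position ortho to the hydroxyl is the future C4a, and the reaction needs only an amine base, which leaves the aldehyde and the MOM ether alone.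

**3 from 1 through 2.** The C8 carbon is present from the start as the formyl group of 1, so no late formylation has to choose between C6 and C8. The three oxygens are told apart by acidity and chelation: the non-chelated 4-hydroxyl of 1 is methylated first (C5–OMe). One of the two equivalent chelated hydroxyls of 2 is then protected (C7–OMOM), and the remaining one (C8a–OH) stays free in 3.

**17 from 15, and 15 from 12 and 13.** The acid is the oxidation product of arylethanol 15 by way of aldehyde 16. The C3'–prenyl bond is cut next: C3' lies between OMOM and OMe, the best site for directed metalation, so 12 is metalated to 14 and allylated with 13. The order is deliberate. Prenyl goes on last, so no ring carrying acidic allylic–benzylic protons has to be metalated.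

**12 from 9 through 10.** The C1'–CH2 bond is placed by bromine–lithium exchange of 10 and hydroxyethylation of aryllithium 11 by epoxide opening. The bromine of commercial 9 fixes the position of the side chain ortho to the protected phenol and para to the methoxy group without any regiochemical choice.

## Alternatives that were turned down

Alternative 1: Ring A is disconnected at C7–C8, C4a–C8a and C6–C7 and built by a vinylketene/siloxyalkyne benzannulation. Irradiation of diazo ketone A1 would trigger a Wolff rearrangement to a vinylketene carrying the C4–C3(aryl)–C2 chain and the C5 methoxy group. A [2+2] addition to siloxyalkyne A2, four-electron ring opening, six-electron ring closure and tautomerisation would give phenol A3, with C7–OH free, C8 as a dimethyl acetal, C8a as a silyl ether and ring C still open.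
- In its favour: every position of ring A is fixed by connectivity, the C7 hydroxyl emerges unprotected, and no selective protection or ortho-selective substitution is needed. On this point it is stronger than the chosen route, which depends on the ortho-aminomethylation of step 3.
- Against it: C3 must be set earlier by a separate asymmetric operation and carried through diazo chemistry. A1 is a fully substituted α-diazo ketone with an α-methoxy enone and is laborious to make. Its carbene can attack the prenyl alkene or electron-rich ring B before it rearranges. A2 is a sensitive ynol ether. Two desilylations and a ring C closure still follow.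
- Comparison: the sequence is clearly longer than the 13 steps (9 linear) proposed here. The chosen route gives up guaranteed ring A regiochemistry but makes the stereocentre and ring C together in one catalytic step from arenes that already carry their oxygens.

Alternative 2: C3–C1' and the C4–O(2') bond are formed together as a pterocarpan, and the C4–O bond is cut reductively afterwards. Oxyarylation of 2H-chromene A4 with ortho-iodophenol A5 under Pd(OAc)2, a chiral bisphosphine and Ag2CO3 would add the aryl group to C3 and the phenol oxygen to C4, giving cis-pterocarpan A6.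
- In its favour: it is convergent, ring C is already at the right oxidation level (no lactone reduction and re-closure), and the 2'-oxygen needs no protecting group. On these points it is stronger than the chosen route.
- Against it: the racemic oxyarylation is well established, but useful enantiocontrol with a chiral ligand is not, so the stereochemistry-defining step would have to be developed. The reductive opening is the deeper problem. Hydrogenolysis would saturate the prenyl group, and dissolving-metal conditions threaten the aryl acetal and other benzylic C–O bonds. The C4 stereocentre is created only to be destroyed.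
- Comparison: the length is comparable, but two unproven operations stand against one precedented catalytic step in the chosen route, which also uses only alkene-compatible reagents after the prenyl group is installed.

Alternative 3: Ring B is disconnected at C1'–C2', C2'–C3' and C4'–C5' and built on a finished chroman. Irradiation of diazo enone A7 would give a vinylketene that combines with alkoxyalkyne A8 to give isoflavan A9, with 2'-OH, 3'-prenyl and 4'-OMe placed by connectivity.
- In its favour: the contiguous hydroxyl/prenyl/methoxy pattern of ring B appears in one step without protecting groups or metalation. This is stronger than the four-step ring B sequence used here.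
- Against it: A9 lacks the C8 formyl group. A late formylation would have to choose C8 over C6 (both ortho to the 7-hydroxyl) and over the activated C5' of ring B, in the presence of the acid-sensitive ortho-prenylphenol. The C3 stereocentre must be set earlier and sits at the γ-position of the enone in A7, where vinylogous enolisation can erode it.
- Comparison: the chosen route carries the C8 carbon from the first step and creates C3 late, leaving it next to a carbonyl for only one further step.

Key step: step 10

Assumption: (R)-benzotetramisole is taken to give the 3R lactone, as the usual model for isothiourea-bound enolates predicts (enolate oxygen syn to sulfur, attack on the face away from the catalyst's phenyl group); the antipodal catalyst is equally available should the sense prove opposite.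

## Route

Step 1
Reactants: 1 2,4,6-trihydroxybenzaldehyde
Product: 2 2,6-dihydroxy-4-methoxybenzaldehyde
Conditions: MeI (1.05 equiv), NaHCO3 (1.2 equiv), DMF, 40 °C
Reagents that add atoms: iodomethane, CI
Why: Williamson methylation; the 4-hydroxyl is para to the formyl group and not hydrogen-bonded, so it is by far the most acidic and is the only one ionised by bicarbonate, while the two chelated ortho hydroxyls stay protonated.

Step 2
Reactants: 2 2,6-dihydroxy-4-methoxybenzaldehyde
Product: 3 2-hydroxy-4-methoxy-6-(methoxymethoxy)benzaldehyde
Conditions: MOMCl (1.05 equiv), iPr2NEt (1.2 equiv), CH2Cl2, 0 °C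
Reagents that add atoms: chloromethyl methyl ether, COCCl
Why: Selective mono-protection; the two hydroxyls of 2 are equivalent, and once one is etherified the other is locked in a strong hydrogen bond to the formyl oxygen and should react much more slowly.

Step 3
Reactants: 3 2-hydroxy-4-methoxy-6-(methoxymethoxy)benzaldehyde
Product: 4 3-[(dimethylamino)methyl]-2-hydroxy-4-methoxy-6-(methoxymethoxy)benzaldehyde
Conditions: CH2=NMe2+ I− (1.1 equiv), Et3N (1.2 equiv), CH2Cl2, 0 → 40 °C
Reagents that add atoms: N,N-dimethylmethyleneiminium iodide, C=[N+](C)C.[I-]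
Why: Phenol Mannich reaction with a preformed iminium salt; the phenoxide–iminium ion pair should deliver the electrophile to C3, the only free position ortho to the hydroxyl (the future C4a), in preference to C5, which is flanked by two alkoxy groups. The aldehyde and the MOM ether are inert to these base-only conditions.

Step 4
Reactants: 4 3-[(dimethylamino)methyl]-2-hydroxy-4-methoxy-6-(methoxymethoxy)benzaldehyde
Product: 7 2-hydroxy-4-methoxy-6-(methoxymethoxy)-3-[(4-methylbenzenesulfonyl)methyl]benzaldehyde, via ammonium iodide 5 (not isolated), via formyl ortho-quinone methide 6 (not isolated)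
Conditions: MeI (1.5 equiv), MeCN, rt; evaporate; TolSO2Na (3 equiv), DMF, 50 °C
Reagents that add atoms: sodium 4-methylbenzenesulfinate, Cc1ccc(cc1)S(=O)[O-].[Na+]
Why: Quaternisation turns the amine into a leaving group, loss of trimethylamine from the phenol gives quinone methide 6, and excess sulfinate captures it at sulfur (elimination–addition, the classical amine exchange of phenolic Mannich bases), the sulfone being the thermodynamic product. No acid is involved, so the MOM ether should survive, and the aldehyde does not add sulfinate irreversibly.

Step 5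
Reactants: 7 2-hydroxy-4-methoxy-6-(methoxymethoxy)-3-[(4-methylbenzenesulfonyl)methyl]benzaldehyde
Product: 8 6-(1,3-dioxolan-2-yl)-3-methoxy-5-(methoxymethoxy)-2-[(4-methylbenzenesulfonyl)methyl]phenol
Conditions: HOCH2CH2OH (5 equiv), HC(OMe)3 (2 equiv), PPTS (10 mol%), CH2Cl2, rt; pH 7 phosphate buffer wash
Reagents that add atoms: ethylene glycol, OCCO
Why: Acid-catalysed acetalisation driven by the orthoformate as water scavenger; the oxocarbenium ion is strongly stabilised by the three ring oxygens so that even the chelated aldehyde should exchange. PPTS at room temperature is too weak to cleave the aryl MOM ether or to ionise the benzylic sulfone, and the neutral work-up avoids the base that would expel sulfinate.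

Step 6
Reactants: 9 2-bromo-5-methoxyphenol
Product: 10 1-bromo-4-methoxy-2-(methoxymethoxy)benzene
Conditions: MOMCl (1.2 equiv), iPr2NEt (1.5 equiv), CH2Cl2, 0 °C → rt
Reagents that add atoms: chloromethyl methyl ether, COCCl
Why: Standard phenol protection; the MOM group stabilises the aryllithium of step 7 by chelation and is the directing group of step 8.

Step 7
Reactants: 10 1-bromo-4-methoxy-2-(methoxymethoxy)benzene
Product: 12 2-[4-methoxy-2-(methoxymethoxy)phenyl]ethan-1-ol, via aryllithium 11 (not isolated)
Conditions: n-BuLi (1.05 equiv), THF, −78 °C; ethylene oxide (5 equiv), −78 °C → rt; aq. NH4Cl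
Reagents that add atoms: ethylene oxide, C1CO1
Why: Bromine–lithium exchange is faster than any deprotonation and fixes the side chain at C1'; the aryllithium opens the epoxide at carbon to give the 2-arylethanol.

Step 8
Reactants: 12 2-[4-methoxy-2-(methoxymethoxy)phenyl]ethan-1-ol; 13 prenyl bromide (1-bromo-3-methylbut-2-ene)
Product: 15 2-[4-methoxy-2-(methoxymethoxy)-3-(3-methylbut-2-en-1-yl)phenyl]ethan-1-ol, via dilithiated alcohol 14 (not isolated)
Conditions: n-BuLi (2.3 equiv), THF, 0 °C; CuBr·SMe2 (10 mol%), 13 (1.4 equiv), −78 → 0 °C; aq. NH4Cl
Reagents that add atoms: none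
Why: Directed ortho-metalation; after the alkoxide forms, the second equivalent of base removes the proton at C3', the only position flanked by both OMOM and OMe, and copper-catalysed allylic substitution of the aryl anion on 13 gives the linear prenyl arene. The lithium alkoxide is a much poorer nucleophile than the aryl–copper species, so C-allylation should dominate.

Step 9
Reactants: 15 2-[4-methoxy-2-(methoxymethoxy)-3-(3-methylbut-2-en-1-yl)phenyl]ethan-1-ol
Product: 17 2-[4-methoxy-2-(methoxymethoxy)-3-(3-methylbut-2-en-1-yl)phenyl]acetic acid, via arylacetaldehyde 16 (not isolated)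
Conditions: TEMPO (20 mol%), PhI(OAc)2 (2.2 equiv), MeCN/H2O (1:1), rt
Reagents that add atoms: water, O
Why: Oxoammonium oxidation of the primary alcohol to aldehyde 16 and, through its hydrate, on to the acid; these conditions are known to spare trisubstituted alkenes, aryl ethers and MOM groups.

Step 10
Reactants: 17 2-[4-methoxy-2-(methoxymethoxy)-3-(3-methylbut-2-en-1-yl)phenyl]acetic acid; 8 6-(1,3-dioxolan-2-yl)-3-methoxy-5-(methoxymethoxy)-2-[(4-methylbenzenesulfonyl)methyl]phenol
Product: 20 (3R)-8-(1,3-dioxolan-2-yl)-5-methoxy-7-(methoxymethoxy)-3-[4-methoxy-2-(methoxymethoxy)-3-(3-methylbut-2-en-1-yl)phenyl]-3,4-dihydro-2H-chromen-2-one, via mixed pivalic anhydride 18 (not isolated), via dioxolane ortho-quinone methide 19 (not isolated)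
Conditions: 17 (1.3 equiv), t-BuCOCl (1.3 equiv), iPr2NEt (1.3 equiv), CH2Cl2, 0 °C; then (R)-benzotetramisole (10 mol%), 8 (1.0 equiv), iPr2NEt (2.5 equiv), −20 °C → rt
Reagents that add atoms: none
Why: Acid 17 is first converted into mixed anhydride 18; the isothiourea is acylated at the less hindered arylacetyl carbonyl and the acyl ammonium ion is deprotonated to the (Z)-ammonium enolate, held coplanar with the catalyst by the oxygen–sulfur contact. In parallel the amine base ionises phenol 8 and p-toluenesulfinate leaves to give quinone methide 19. The enolate carbon (C3) adds to the exocyclic methylene (C4) of 19 with rearomatisation of ring A, and the resulting aryloxide closes ring C by attack on the acyl ammonium carbonyl (6-exo-trig acyl substitution), forming O1–C2 and releasing the catalyst. The closest known reaction type is the isothiourea- or carbene-catalysed formal [4+2] cycloaddition of ortho-quinone methides generated in situ with ammonium or azolium enolates to give 3,4-dihydrocoumarins. C3 is the only new stereocentre; it is set by the catalyst, whose phenyl group shields one face of the planar enolate so that C4 is attached anti to it, which for (R)-benzotetramisole is predicted to give 3R. The step needs enantiofacial control and C–C bond formation ahead of O-acylation of the phenol: 19 has a single, unsubstituted electrophilic carbon, the phenol of 8 is flanked by two ortho substituents and should be slow to acylate directly, and its electron-rich ring lets sulfinate leave under a tertiary amine alone. The mild amine base and low temperature should keep the α-aryl lactone from epimerising.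

Step 11
Reactants: 20 (3R)-8-(1,3-dioxolan-2-yl)-5-methoxy-7-(methoxymethoxy)-3-[4-methoxy-2-(methoxymethoxy)-3-(3-methylbut-2-en-1-yl)phenyl]-3,4-dihydro-2H-chromen-2-one
Product: 21 6-(1,3-dioxolan-2-yl)-2-{(2R)-3-hydroxy-2-[4-methoxy-2-(methoxymethoxy)-3-(3-methylbut-2-en-1-yl)phenyl]propyl}-3-methoxy-5-(methoxymethoxy)phenol
Conditions: LiBH4 (2 equiv), THF, 0 °C
Reagents that add atoms: none
Why: Hydride reduction of an aryl ester (phenolic lactone) is fast at 0 °C and gives the primary alcohol and the free phenol; acetal, MOM ethers and alkene are inert, and the short, cold exposure should preserve C3 until the carbonyl is gone.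

Step 12
Reactants: 21 6-(1,3-dioxolan-2-yl)-2-{(2R)-3-hydroxy-2-[4-methoxy-2-(methoxymethoxy)-3-(3-methylbut-2-en-1-yl)phenyl]propyl}-3-methoxy-5-(methoxymethoxy)phenol
Product: 22 (3R)-8-(1,3-dioxolan-2-yl)-5-methoxy-7-(methoxymethoxy)-3-[4-methoxy-2-(methoxymethoxy)-3-(3-methylbut-2-en-1-yl)phenyl]-3,4-dihydro-2H-chromene
Conditions: PPh3 (1.5 equiv), DIAD (1.5 equiv), THF, 0 °C → rt
Reagents that add atoms: none
Why: Intramolecular Mitsunobu etherification; the primary alcohol is activated as an alkoxyphosphonium ion and displaced by the phenol (6-exo-tet), re-forming O1–C2. C3 is not a reacting centre, so its configuration is kept.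

Step 13
Reactants: 22 (3R)-8-(1,3-dioxolan-2-yl)-5-methoxy-7-(methoxymethoxy)-3-[4-methoxy-2-(methoxymethoxy)-3-(3-methylbut-2-en-1-yl)phenyl]-3,4-dihydro-2H-chromene
Product: 23 (3R)-7-hydroxy-3-[2-hydroxy-4-methoxy-3-(3-methylbut-2-en-1-yl)phenyl]-5-methoxy-3,4-dihydro-2H-chromene-8-carbaldehyde
Conditions: 3 M aq. HCl, MeOH/THF, 40 °C
Reagents that add atoms: water, O
Why: Acid hydrolysis of three acetal-type groups in one operation; the dioxolane should open first, the C7 MOM ether next to the freed carbonyl is then chelation-labile, and the ring B MOM ether goes last. Acid strength and temperature stay below what is needed to add the 2'-phenol across the prenyl double bond.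

## Compound list

1 | 2,4,6-trihydroxybenzaldehyde | O=Cc1c(O)cc(O)cc1O | starting material
2 | 2,6-dihydroxy-4-methoxybenzaldehyde | COc1cc(O)c(C=O)c(O)c1 | intermediate
3 | 2-hydroxy-4-methoxy-6-(methoxymethoxy)benzaldehyde | COCOc1cc(OC)cc(O)c1C=O | intermediate
4 | 3-[(dimethylamino)methyl]-2-hydroxy-4-methoxy-6-(methoxymethoxy)benzaldehyde | CN(C)Cc1c(O)c(C=O)c(OCOC)cc1OC | intermediate
5 | 1-[3-formyl-2-hydroxy-6-methoxy-4-(methoxymethoxy)phenyl]-N,N,N-trimethylmethanaminium iodide (formed in situ) | C[N+](C)(C)Cc1c(O)c(C=O)c(OCOC)cc1OC.[I-] | intermediate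
6 | 4-methoxy-2-(methoxymethoxy)-5-methylidene-6-oxocyclohexa-1,3-diene-1-carbaldehyde (formyl ortho-quinone methide, formed in situ) | C=C1C(=O)C(C=O)=C(OCOC)C=C1OC | intermediate
7 | 2-hydroxy-4-methoxy-6-(methoxymethoxy)-3-[(4-methylbenzenesulfonyl)methyl]benzaldehyde | Cc1ccc(cc1)S(=O)(=O)Cc1c(O)c(C=O)c(OCOC)cc1OC | intermediate
8 | 6-(1,3-dioxolan-2-yl)-3-methoxy-5-(methoxymethoxy)-2-[(4-methylbenzenesulfonyl)methyl]phenol | Cc1ccc(cc1)S(=O)(=O)Cc1c(O)c(C2OCCO2)c(OCOC)cc1OC | intermediate
9 | 2-bromo-5-methoxyphenol | Oc1cc(OC)ccc1Br | starting material
10 | 1-bromo-4-methoxy-2-(methoxymethoxy)benzene | COCOc1cc(OC)ccc1Br | intermediate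
11 | [4-methoxy-2-(methoxymethoxy)phenyl]lithium (formed in situ) | [Li]c1ccc(OC)cc1OCOC | intermediate
12 | 2-[4-methoxy-2-(methoxymethoxy)phenyl]ethan-1-ol | OCCc1ccc(OC)cc1OCOC | intermediate
13 | prenyl bromide (1-bromo-3-methylbut-2-ene) | CC(C)=CCBr | starting material
14 | lithium 2-[3-lithio-4-methoxy-2-(methoxymethoxy)phenyl]ethoxide (formed in situ) | [Li]OCCc1ccc(OC)c([Li])c1OCOC | intermediate
15 | 2-[4-methoxy-2-(methoxymethoxy)-3-(3-methylbut-2-en-1-yl)phenyl]ethan-1-ol | OCCc1ccc(OC)c(CC=C(C)C)c1OCOC | intermediate
16 | 2-[4-methoxy-2-(methoxymethoxy)-3-(3-methylbut-2-en-1-yl)phenyl]acetaldehyde (formed in situ) | O=CCc1ccc(OC)c(CC=C(C)C)c1OCOC | intermediate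
17 | 2-[4-methoxy-2-(methoxymethoxy)-3-(3-methylbut-2-en-1-yl)phenyl]acetic acid | OC(=O)Cc1ccc(OC)c(CC=C(C)C)c1OCOC | intermediate
18 | 2-[4-methoxy-2-(methoxymethoxy)-3-(3-methylbut-2-en-1-yl)phenyl]acetic 2,2-dimethylpropanoic anhydride (formed in situ) | CC(C)(C)C(=O)OC(=O)Cc1ccc(OC)c(CC=C(C)C)c1OCOC | intermediate
19 | 2-(1,3-dioxolan-2-yl)-5-methoxy-3-(methoxymethoxy)-6-methylidenecyclohexa-2,4-dien-1-one (dioxolane ortho-quinone methide, formed in situ) | C=C1C(=O)C(C2OCCO2)=C(OCOC)C=C1OC | intermediate
20 | (3R)-8-(1,3-dioxolan-2-yl)-5-methoxy-7-(methoxymethoxy)-3-[4-methoxy-2-(methoxymethoxy)-3-(3-methylbut-2-en-1-yl)phenyl]-3,4-dihydro-2H-chromen-2-one | COc1ccc([C@@H]2C(=O)Oc3c(C4OCCO4)c(OCOC)cc(OC)c3C2)c(OCOC)c1CC=C(C)C | intermediate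
21 | 6-(1,3-dioxolan-2-yl)-2-{(2R)-3-hydroxy-2-[4-methoxy-2-(methoxymethoxy)-3-(3-methylbut-2-en-1-yl)phenyl]propyl}-3-methoxy-5-(methoxymethoxy)phenol | COc1ccc([C@@H](Cc2c(O)c(C3OCCO3)c(OCOC)cc2OC)CO)c(OCOC)c1CC=C(C)C | intermediate
22 | (3R)-8-(1,3-dioxolan-2-yl)-5-methoxy-7-(methoxymethoxy)-3-[4-methoxy-2-(methoxymethoxy)-3-(3-methylbut-2-en-1-yl)phenyl]-3,4-dihydro-2H-chromene | COc1ccc([C@@H]2COc3c(C4OCCO4)c(OCOC)cc(OC)c3C2)c(OCOC)c1CC=C(C)C | intermediate
23 | (3R)-7-hydroxy-3-[2-hydroxy-4-methoxy-3-(3-methylbut-2-en-1-yl)phenyl]-5-methoxy-3,4-dihydro-2H-chromene-8-carbaldehyde | COc1ccc([C@@H]2COc3c(C=O)c(O)cc(OC)c3C2)c(O)c1CC=C(C)C | target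

## Step count and least certain steps

Total: 13 steps. Longest linear sequence: 9 steps (steps 1–5 and 10–13); the ring B branch is 4 steps (6–9).

**Step 10 (key step).** Three processes can undermine it. Direct O-acylation of the phenol of 8 by 18 or by the acyl ammonium ion would block release of 19. Self-condensation of 19 can compete if the enolate is formed too slowly. Facial control may be incomplete with an arylacetic acid that carries an ortho substituent, and the product can epimerise at C3 under the amine base. The fallback replaces catalyst control by auxiliary control. Acid 17 is converted through 18 into the imide with lithiated (4R)-4-benzyl-1,3-oxazolidin-2-one, giving (4R)-4-benzyl-3-{[4-methoxy-2-(methoxymethoxy)-3-(3-methylbut-2-en-1-yl)phenyl]acetyl}-1,3-oxazolidin-2-one F1. Its sodium enolate (NaHMDS, two equivalents, one of which ionises the phenol of 8) is alkylated at −78 → −20 °C by the quinone methide 19 released from 8. By the usual chelated Z-enolate model the benzyl group of the auxiliary directs attack to the face that gives the 2R adduct, (4R)-4-benzyl-3-{(2R)-3-[3-(1,3-dioxolan-2-yl)-2-hydroxy-6-methoxy-4-(methoxymethoxy)phenyl]-2-[4-methoxy-2-(methoxymethoxy)-3-(3-methylbut-2-en-1-yl)phenyl]propanoyl}-1,3-oxazolidin-2-one F2. LiBH4 then removes the auxiliary reductively and gives 21 directly; any 20 formed by lactonisation of the adduct is reduced to the same 21. The fallback sets out from 17 and 8 and returns at 21.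

**Step 3.** The phenol of 3 is tied up in the chelate with the formyl group, so aminomethylation may be slow, and it may occur at C5 (para to the phenol) or twice. The fallback frees the phenol from the chelate first and then uses a reaction that is ortho-specific by mechanism. Aldehyde 3 is acetalised (ethylene glycol, HC(OMe)3, PPTS) to 2-(1,3-dioxolan-2-yl)-5-methoxy-3-(methoxymethoxy)phenol F3. This is formylated through its magnesium phenoxide (MgCl2, Et3N, paraformaldehyde, MeCN, reflux) to 3-(1,3-dioxolan-2-yl)-2-hydroxy-6-methoxy-4-(methoxymethoxy)benzaldehyde F4. Reductive amination with dimethylamine and NaBH(OAc)3 gives 2-[(dimethylamino)methyl]-6-(1,3-dioxolan-2-yl)-3-methoxy-5-(methoxymethoxy)phenol F5. Methylation with MeI to 1-[3-(1,3-dioxolan-2-yl)-2-hydroxy-6-methoxy-4-(methoxymethoxy)phenyl]-N,N,N-trimethylmethanaminium iodide F6 and exchange with TolSO2Na in DMF, by the same elimination–addition as in step 4, then give 8. It sets out from 3 and returns at 8.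

**Step 5.** The aldehyde of 7 is chelated and flanked by two substituents, so acetalisation may stall. Longer acid exposure may exchange the MOM ether, the very electron-rich acetal may revert on silica, and any basic work-up would expel sulfinate. The fallback moves the acetalisation behind the key step, where the chelating phenol is gone. Sulfone 7 is taken into the cycloaddition with 17 (activated as 18) and (R)-benzotetramisole under the conditions of step 10; methide 6 is released from 7, and the hindered, electron-rich aldehyde is not expected to react with the ammonium enolate. This gives (3R)-5-methoxy-7-(methoxymethoxy)-3-[4-methoxy-2-(methoxymethoxy)-3-(3-methylbut-2-en-1-yl)phenyl]-2-oxo-3,4-dihydro-2H-chromene-8-carbaldehyde F7. Its aldehyde is acetalised under aprotic conditions (1,2-bis(trimethylsilyloxy)ethane, TMSOTf cat., CH2Cl2, −78 °C) to 20. It sets out from 7 and returns at 20.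

**Step 8.** O-Prenylation of the alkoxide or incomplete ring metalation through aggregation of the dilithio species can lower the yield. The fallback masks the alcohol. Compound 12 is silylated to tert-butyl{2-[4-methoxy-2-(methoxymethoxy)phenyl]ethoxy}dimethylsilane F8. This is metalated with one equivalent of n-BuLi and allylated with 13 to tert-butyl{2-[4-methoxy-2-(methoxymethoxy)-3-(3-methylbut-2-en-1-yl)phenyl]ethoxy}dimethylsilane F9. TBAF then gives 15. It sets out from 12 and returns at 15.

**Step 13.** The hindered ring B MOM ether cleaves slowest. Pushing the acid may add the 2'-hydroxyl across the prenyl double bond, or let formaldehyde-derived cations be recaptured by electron-rich ring A. The fallback separates the groups and removes the MOM ethers without protic acid. PPTS in wet acetone opens only the dioxolane of 22 to give (3R)-5-methoxy-7-(methoxymethoxy)-3-[4-methoxy-2-(methoxymethoxy)-3-(3-methylbut-2-en-1-yl)phenyl]-3,4-dihydro-2H-chromene-8-carbaldehyde F10. The two aryl MOM ethers are then cleaved with TMSOTf and 2,2'-bipyridyl in MeCN at 0 °C, followed by water, to give 23. It sets out from 22 and returns at 23.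

## Further compounds

F1 | step 10 | (4R)-4-benzyl-3-{[4-methoxy-2-(methoxymethoxy)-3-(3-methylbut-2-en-1-yl)phenyl]acetyl}-1,3-oxazolidin-2-one | O=C1OC[C@@H](Cc2ccccc2)N1C(=O)Cc1ccc(OC)c(CC=C(C)C)c1OCOC
F2 | step 10 | (4R)-4-benzyl-3-{(2R)-3-[3-(1,3-dioxolan-2-yl)-2-hydroxy-6-methoxy-4-(methoxymethoxy)phenyl]-2-[4-methoxy-2-(methoxymethoxy)-3-(3-methylbut-2-en-1-yl)phenyl]propanoyl}-1,3-oxazolidin-2-one | O=C1OC[C@@H](Cc2ccccc2)N1C(=O)[C@H](Cc1c(O)c(C2OCCO2)c(OCOC)cc1OC)c1ccc(OC)c(CC=C(C)C)c1OCOC
F3 | step 3 | 2-(1,3-dioxolan-2-yl)-5-methoxy-3-(methoxymethoxy)phenol | COCOc1cc(OC)cc(O)c1C1OCCO1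
F4 | step 3 | 3-(1,3-dioxolan-2-yl)-2-hydroxy-6-methoxy-4-(methoxymethoxy)benzaldehyde | O=Cc1c(O)c(C2OCCO2)c(OCOC)cc1OC
F5 | step 3 | 2-[(dimethylamino)methyl]-6-(1,3-dioxolan-2-yl)-3-methoxy-5-(methoxymethoxy)phenol | CN(C)Cc1c(O)c(C2OCCO2)c(OCOC)cc1OC
F6 | step 3 | 1-[3-(1,3-dioxolan-2-yl)-2-hydroxy-6-methoxy-4-(methoxymethoxy)phenyl]-N,N,N-trimethylmethanaminium iodide | C[N+](C)(C)Cc1c(O)c(C2OCCO2)c(OCOC)cc1OC.[I-]
F7 | step 5 | (3R)-5-methoxy-7-(methoxymethoxy)-3-[4-methoxy-2-(methoxymethoxy)-3-(3-methylbut-2-en-1-yl)phenyl]-2-oxo-3,4-dihydro-2H-chromene-8-carbaldehyde | COc1ccc([C@@H]2C(=O)Oc3c(C=O)c(OCOC)cc(OC)c3C2)c(OCOC)c1CC=C(C)C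
F8 | step 8 | tert-butyl{2-[4-methoxy-2-(methoxymethoxy)phenyl]ethoxy}dimethylsilane | CC(C)(C)[Si](C)(C)OCCc1ccc(OC)cc1OCOC
F9 | step 8 | tert-butyl{2-[4-methoxy-2-(methoxymethoxy)-3-(3-methylbut-2-en-1-yl)phenyl]ethoxy}dimethylsilane | CC(C)(C)[Si](C)(C)OCCc1ccc(OC)c(CC=C(C)C)c1OCOC
F10 | step 13 | (3R)-5-methoxy-7-(methoxymethoxy)-3-[4-methoxy-2-(methoxymethoxy)-3-(3-methylbut-2-en-1-yl)phenyl]-3,4-dihydro-2H-chromene-8-carbaldehyde | COc1ccc([C@@H]2COc3c(C=O)c(OCOC)cc(OC)c3C2)c(OCOC)c1CC=C(C)C
A1 | alternative 1 | (6R)-7-[(tert-butyldimethylsilyl)oxy]-4-diazo-2-methoxy-6-[4-methoxy-2-(methoxymethoxy)-3-(3-methylbut-2-en-1-yl)phenyl]hept-1-en-3-one | C=C(OC)C(=O)C(=[N+]=[N-])C[C@@H](CO[Si](C)(C)C(C)(C)C)c1ccc(OC)c(CC=C(C)C)c1OCOC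
A2 | alternative 1 | [(3,3-dimethoxyprop-1-yn-1-yl)oxy]tri(propan-2-yl)silane | COC(OC)C#CO[Si](C(C)C)(C(C)C)C(C)C
A3 | alternative 1 | 4-{(2R)-3-[(tert-butyldimethylsilyl)oxy]-2-[4-methoxy-2-(methoxymethoxy)-3-(3-methylbut-2-en-1-yl)phenyl]propyl}-2-(dimethoxymethyl)-5-methoxy-3-{[tri(propan-2-yl)silyl]oxy}phenol | COc1ccc([C@@H](Cc2c(OC)cc(O)c(C(OC)OC)c2O[Si](C(C)C)(C(C)C)C(C)C)CO[Si](C)(C)C(C)(C)C)c(OCOC)c1CC=C(C)C
A4 | alternative 2 | 8-(1,3-dioxolan-2-yl)-5-methoxy-7-(methoxymethoxy)-2H-chromene | COc1cc(OCOC)c(C2OCCO2)c2OCC=Cc12
A5 | alternative 2 | 6-iodo-3-methoxy-2-(3-methylbut-2-en-1-yl)phenol | COc1ccc(I)c(O)c1CC=C(C)C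
A6 | alternative 2 | cis-fused pterocarpan with 1,9-dimethoxy, 3-(methoxymethoxy), 4-(1,3-dioxolan-2-yl) and 10-(3-methylbut-2-en-1-yl) groups | COc1ccc2c(c1CC=C(C)C)O[C@H]1c3c(OC)cc(OCOC)c(C4OCCO4)c3OC[C@@H]21
A7 | alternative 3 | (3E)-1-diazo-4-[(3R)-5-methoxy-7-{[tri(propan-2-yl)silyl]oxy}-3,4-dihydro-2H-chromen-3-yl]but-3-en-2-one | [N-]=[N+]=CC(=O)/C=C/[C@@H]1COc2cc(O[Si](C(C)C)(C(C)C)C(C)C)cc(OC)c2C1
A8 | alternative 3 | 1-methoxy-5-methylhex-4-en-1-yne | COC#CCC=C(C)C
A9 | alternative 3 | 6-methoxy-3-[(3R)-5-methoxy-7-{[tri(propan-2-yl)silyl]oxy}-3,4-dihydro-2H-chromen-3-yl]-2-(3-methylbut-2-en-1-yl)phenol | COc1ccc([C@@H]2COc3cc(O[Si](C(C)C)(C(C)C)C(C)C)cc(OC)c3C2)c(O)c1CC=C(C)C
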